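Ring B (C1'–C6') is a para-alkylphenol with bromine at C3', that is, the aromatized form of a 4-substituted cyclohex-2-enone whose two carbons next to the carbonyl are equivalent. Everything rests on cutting C1'–C6' and C2'–C3': one amine-catalysed Michael addition/aldol condensation of a 3-arylpropanal with methyl vinyl ketone builds ring B on the benzylic bridge as a cyclohexenone, which is later dehydrogenated and brominated once. The precursor is the finished ring A (C1 ester, C3 and C4 methyl ethers, C5 bromine) carrying a 3-oxopropyl chain at C2, placed there by a Claisen rearrangement ortho to the C3 oxygen.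

Key step: step 7

Assumption: the target has no stereocentre, so the racemic centre C1' formed in step 7 needs no control; methyl 3-bromo-4,5-dihydroxybenzoate (1) is taken as a catalogue compound. Ring A is numbered C1 (ester carbon, later CH2OH), C2 (bridge), C3/C4 (oxygens), C5 (Br) throughout.

Step 1
Reactants: 1 methyl 3-bromo-4,5-dihydroxybenzoate
Product: 2 methyl 3-bromo-5-hydroxy-4-methoxybenzoate
Conditions: MeI (1.05 equiv), Li2CO3 (1.1 equiv), DMF, 40 °C
Reagents that add atoms: iodomethane, CI
Why: Regioselective Williamson etherification: the 4-OH, para to the ester and ortho to bromine, is by far the more acidic phenol, so the weak base forms only its phenoxide, which is methylated while the other OH stays protonated.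

Step 2
Reactants: 2 methyl 3-bromo-5-hydroxy-4-methoxybenzoate; 3 allyl bromide (3-bromoprop-1-ene)
Product: 4 methyl 3-bromo-4-methoxy-5-(prop-2-en-1-yloxy)benzoate
Conditions: K2CO3, acetone, reflux
Reagents that add atoms: none
Why: Williamson etherification (SN2) of the one remaining phenoxide with a reactive allylic bromide; no other nucleophilic site is present.

Step 3
Reactants: 4 methyl 3-bromo-4-methoxy-5-(prop-2-en-1-yloxy)benzoate
Product: 5 methyl 5-bromo-3-hydroxy-4-methoxy-2-(prop-2-en-1-yl)benzoate
Conditions: PhNEt2, 195 °C, sealed tube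
Reagents that add atoms: none
Why: Aromatic Claisen rearrangement: the [3,3]-sigmatropic shift delivers the allyl group to C2, the only ortho carbon of the ether that carries hydrogen (the other bears OMe), and enolization restores the arene, as is known for 3-allyloxy-4-methoxybenzoyl compounds.

Step 4
Reactants: 5 methyl 5-bromo-3-hydroxy-4-methoxy-2-(prop-2-en-1-yl)benzoate
Product: 6 methyl 5-bromo-3,4-dimethoxy-2-(prop-2-en-1-yl)benzoate
Conditions: MeI, K2CO3, DMF, rt
Reagents that add atoms: iodomethane, CI
Why: Williamson etherification of the unmasked 3-OH, which must be capped so that it can neither form a lactol with the later aldehyde nor add to the enone.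

Step 5
Reactants: 6 methyl 5-bromo-3,4-dimethoxy-2-(prop-2-en-1-yl)benzoate
Product: 8 methyl 5-bromo-2-(3-hydroxypropyl)-3,4-dimethoxybenzoate, via B-alkyl-9-BBN borane 7 (not isolated)
Conditions: 9-BBN (1.3 equiv), THF, 0 °C to rt; then 30% H2O2, aq. NaOAc, 0 °C to rt
Reagents that add atoms: hydrogen peroxide, OO (the boron residue of 7 comes from 9-BBN, B1C2CCCC1CCC2, and is lost again)
Why: Brown hydroboration–oxidation: the bulky borane places boron on the terminal carbon of the allyl group (anti-Markovnikov) without touching ester or aryl bromide, and buffered peroxide replaces boron by OH with the ester intact.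

Step 6
Reactants: 8 methyl 5-bromo-2-(3-hydroxypropyl)-3,4-dimethoxybenzoate
Product: 9 methyl 5-bromo-3,4-dimethoxy-2-(3-oxopropyl)benzoate
Conditions: TEMPO (10 mol %), PhI(OAc)2 (1.1 equiv), CH2Cl2, rt
Reagents that add atoms: none
Why: Oxoammonium (TEMPO)/PhI(OAc)2 oxidation of a primary alcohol stops at the aldehyde in anhydrous CH2Cl2 and tolerates aryl bromide, ester and ethers.

Step 7
Reactants: 9 methyl 5-bromo-3,4-dimethoxy-2-(3-oxopropyl)benzoate; 10 methyl vinyl ketone (but-3-en-2-one)
Product: 13 racemic methyl 5-bromo-3,4-dimethoxy-2-[(4-oxocyclohex-2-en-1-yl)methyl]benzoate, via diethylamine enamine 11 (not isolated), via keto aldehyde 12 (not isolated)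
Conditions: 10 (1.5 equiv), Et2NSiMe3 (20 mol %), MeCN, reflux; then piperidine/AcOH (20 mol % each), toluene, reflux, Dean–Stark
Reagents that add atoms: none
Why: The amine released from Et2NSiMe3 condenses with 9 to the E-enamine 11, whose α-carbon (the future C1') adds to the terminal carbon of 10 (bond C1'–C6'); hydrolysis, or exchange with a further molecule of 9, returns the amine and frees keto aldehyde 12. Piperidinium acetate then activates the aldehyde as its iminium ion, the methyl-side enol (or enamine) of the ketone attacks it (bond C2'–C3') and elimination delivers the conjugated enone. The closest known reaction type is the amine-catalysed Michael addition of aldehydes to vinyl ketones followed by aldol cyclodehydration, a Robinson-type annulation to 4-substituted cyclohex-2-enones. Ring B closes in a 6-(enolendo)-exo-trig mode, the enol double bond lying inside the forming ring. The stereocentre C1' arises in the Michael step without any controlling element, so 13 is racemic, which is harmless because C1' becomes aromatic in step 8. The step needs single alkylation and closure through the methyl group: the α-branch created by the first addition hinders a second enamine addition, only the CH3 terminus can reach the aldehyde in a six-membered ring (the CH2 side or the aldehyde α-carbon would give four-membered rings), and the hydroxide-free amine/acid medium keeps the enol from acylating the neighbouring C1 ester and leaves that ester unhydrolysed.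

Step 8
Reactants: 13 racemic methyl 5-bromo-3,4-dimethoxy-2-[(4-oxocyclohex-2-en-1-yl)methyl]benzoate
Product: 14 methyl 5-bromo-2-(4-hydroxybenzyl)-3,4-dimethoxybenzoate
Conditions: CuBr2 (2.2 equiv), LiBr (1.1 equiv), MeCN, reflux
Reagents that add atoms: none
Why: Halogen-mediated dehydrogenation of a cyclohexenone (CuBr2/LiBr aromatization): α-bromination of the enone, loss of HBr and enolization give the phenol and erase the C1' stereocentre, while the electron-poor, almost fully substituted ring A is left alone.

Step 9
Reactants: 14 methyl 5-bromo-2-(4-hydroxybenzyl)-3,4-dimethoxybenzoate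
Product: 15 methyl 5-bromo-2-(3-bromo-4-hydroxybenzyl)-3,4-dimethoxybenzoate
Conditions: NBS (1.0 equiv), p-TsOH·H2O (10 mol %), MeOH, rt
Reagents that add atoms: N-bromosuccinimide, O=C1CCC(=O)N1Br
Why: Electrophilic aromatic bromination ortho to the free phenol of ring B with one equivalent of bromenium source: the para position is blocked, the two ortho carbons (C3'/C5') are equivalent, and ring A, deactivated by ester and bromine with only C6 open, does not compete.

Step 10
Reactants: 15 methyl 5-bromo-2-(3-bromo-4-hydroxybenzyl)-3,4-dimethoxybenzoate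
Product: 16 methyl 5-bromo-2-(3-bromo-4-hydroxybenzyl)-3,4-dihydroxybenzoate
Conditions: BBr3 (5 equiv), CH2Cl2, −78 °C to 0 °C; then ice water
Reagents that add atoms: none
Why: Lewis acid ether cleavage with BBr3 (boron coordination, then bromide SN2 at methyl) removes both aryl methyl ethers at low temperature, at which the methyl ester should survive.

Step 11
Reactants: 16 methyl 5-bromo-2-(3-bromo-4-hydroxybenzyl)-3,4-dihydroxybenzoate
Product: 17 5-bromo-2-(3-bromo-4-hydroxybenzyl)-3,4-dihydroxybenzyl alcohol, the target (6-bromo-3-[(3-bromo-4-hydroxyphenyl)methyl]-4-(hydroxymethyl)benzene-1,2-diol)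
Conditions: i-Bu2AlH (7 equiv), THF–toluene, 0 °C to rt; then aq. KNaC4H4O6
Reagents that add atoms: none
Why: Hydride reduction of an ester with excess i-Bu2AlH: the three phenols are first converted into aluminium phenoxides, the ester is then reduced to the primary alcohol as is known for unprotected hydroxybenzoate and hydroxycinnamate esters, and the aryl bromides are inert to this reagent at or below room temperature.

Compound list
1 | methyl 3-bromo-4,5-dihydroxybenzoate | COC(=O)c1cc(O)c(O)c(Br)c1 | starting material
2 | methyl 3-bromo-5-hydroxy-4-methoxybenzoate | COC(=O)c1cc(O)c(OC)c(Br)c1 | intermediate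
3 | allyl bromide (3-bromoprop-1-ene) | C=CCBr | starting material
4 | methyl 3-bromo-4-methoxy-5-(prop-2-en-1-yloxy)benzoate | COC(=O)c1cc(OCC=C)c(OC)c(Br)c1 | intermediate
5 | methyl 5-bromo-3-hydroxy-4-methoxy-2-(prop-2-en-1-yl)benzoate | COC(=O)c1cc(Br)c(OC)c(O)c1CC=C | intermediate
6 | methyl 5-bromo-3,4-dimethoxy-2-(prop-2-en-1-yl)benzoate | COC(=O)c1cc(Br)c(OC)c(OC)c1CC=C | intermediate
7 | B-alkyl-9-BBN borane, methyl 2-[3-(9-borabicyclo[3.3.1]nonan-9-yl)propyl]-5-bromo-3,4-dimethoxybenzoate | COC(=O)c1cc(Br)c(OC)c(OC)c1CCCB1C2CCCC1CCC2 | intermediate (not isolated)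
8 | methyl 5-bromo-2-(3-hydroxypropyl)-3,4-dimethoxybenzoate | COC(=O)c1cc(Br)c(OC)c(OC)c1CCCO | intermediate
9 | methyl 5-bromo-3,4-dimethoxy-2-(3-oxopropyl)benzoate | COC(=O)c1cc(Br)c(OC)c(OC)c1CCC=O | intermediate
10 | methyl vinyl ketone (but-3-en-2-one) | C=CC(C)=O | starting material
11 | diethylamine enamine, methyl 5-bromo-2-[(2E)-3-(diethylamino)prop-2-en-1-yl]-3,4-dimethoxybenzoate | COC(=O)c1cc(Br)c(OC)c(OC)c1C/C=C/N(CC)CC | intermediate (not isolated)
12 | keto aldehyde, racemic methyl 5-bromo-2-(2-formyl-5-oxohexyl)-3,4-dimethoxybenzoate | COC(=O)c1cc(Br)c(OC)c(OC)c1CC(C=O)CCC(C)=O | intermediate (not isolated)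
13 | racemic methyl 5-bromo-3,4-dimethoxy-2-[(4-oxocyclohex-2-en-1-yl)methyl]benzoate | COC(=O)c1cc(Br)c(OC)c(OC)c1CC1CCC(=O)C=C1 | intermediate
14 | methyl 5-bromo-2-(4-hydroxybenzyl)-3,4-dimethoxybenzoate | COC(=O)c1cc(Br)c(OC)c(OC)c1Cc1ccc(O)cc1 | intermediate
15 | methyl 5-bromo-2-(3-bromo-4-hydroxybenzyl)-3,4-dimethoxybenzoate | COC(=O)c1cc(Br)c(OC)c(OC)c1Cc1ccc(O)c(Br)c1 | intermediate
16 | methyl 5-bromo-2-(3-bromo-4-hydroxybenzyl)-3,4-dihydroxybenzoate | COC(=O)c1cc(Br)c(O)c(O)c1Cc1ccc(O)c(Br)c1 | intermediate
17 | 5-bromo-2-(3-bromo-4-hydroxybenzyl)-3,4-dihydroxybenzyl alcohol (achiral) | OCc1cc(Br)c(O)c(O)c1Cc1ccc(O)c(Br)c1 | target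

Total step count: 11. Longest linear sequence: 11 steps (1 to 17).

Steps most likely to fail

Risk 1, step 7. The conjugate addition may run on to a second alkylation, the enone may polymerize under amine catalysis, or the cyclodehydration may stall at the open keto aldehyde. The fallback sets out from 9 and comes back to the route at 12. Aldehyde 9 would be converted with Me3SiCl, NaI and Et3N in MeCN at rt into the trimethylsilyl enol ether, methyl 5-bromo-3,4-dimethoxy-2-[3-(trimethylsilyloxy)prop-2-en-1-yl]benzoate F1. A Mukaiyama–Michael addition of F1 to 10 (BF3·OEt2, i-PrOH, MeNO2, −20 °C) would then give keto aldehyde 12 as an isolated, purified compound. Compound 12 would be closed to 13 with piperidine/AcOH in refluxing toluene as in step 7. This replaces amine catalysis in the C–C bond formation by Lewis acid activation of the enone and a preformed enol derivative.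

Risk 2, step 11. Hydride transfer to an ester conjugated with an aluminium phenoxide may be slow, and forcing it may cause loss of the new benzylic oxygen by elimination to a quinone methide and further reduction. The fallback sets out from 16 and comes back at 17. The three phenols would be silylated (t-BuMe2SiOTf, 2,6-lutidine, CH2Cl2, 0 °C) to the tris-silyl ether methyl 5-bromo-2-[3-bromo-4-(tert-butyldimethylsilyloxy)benzyl]-3,4-bis(tert-butyldimethylsilyloxy)benzoate F2. The now unconjugated ester would be reduced with i-Bu2AlH (2.5 equiv) in CH2Cl2 at −78 °C to {5-bromo-2-[3-bromo-4-(tert-butyldimethylsilyloxy)benzyl]-3,4-bis(tert-butyldimethylsilyloxy)phenyl}methanol F3. The silyl groups would be removed with Bu4NF buffered with AcOH in THF at 0 °C to give 17.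

Risk 3, step 1. Regiocontrol in the mono-alkylation may be lost, with methylation at the other oxygen or at both. The fallback sets out from 1 and comes back at 4, reversing the order of the two alkylations. The dianion of 1 (NaH, 2.2 equiv, DMSO, rt) reacts at its more basic, less stabilized 5-oxygen, so one equivalent of 3 would give methyl 3-bromo-4-hydroxy-5-(prop-2-en-1-yloxy)benzoate F4. Its remaining acidic 4-OH would then be methylated (MeI, K2CO3, DMF) to give 4.

Further compounds
F1 | step 7 | methyl 5-bromo-3,4-dimethoxy-2-[3-(trimethylsilyloxy)prop-2-en-1-yl]benzoate (E/Z mixture) | COC(=O)c1cc(Br)c(OC)c(OC)c1CC=CO[Si](C)(C)C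
F2 | step 11 | methyl 5-bromo-2-[3-bromo-4-(tert-butyldimethylsilyloxy)benzyl]-3,4-bis(tert-butyldimethylsilyloxy)benzoate | COC(=O)c1cc(Br)c(O[Si](C)(C)C(C)(C)C)c(O[Si](C)(C)C(C)(C)C)c1Cc1ccc(O[Si](C)(C)C(C)(C)C)c(Br)c1
F3 | step 11 | {5-bromo-2-[3-bromo-4-(tert-butyldimethylsilyloxy)benzyl]-3,4-bis(tert-butyldimethylsilyloxy)phenyl}methanol | OCc1cc(Br)c(O[Si](C)(C)C(C)(C)C)c(O[Si](C)(C)C(C)(C)C)c1Cc1ccc(O[Si](C)(C)C(C)(C)C)c(Br)c1
F4 | step 1 | methyl 3-bromo-4-hydroxy-5-(prop-2-en-1-yloxy)benzoate | COC(=O)c1cc(OCC=C)c(O)c(Br)c1
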